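The route disconnects the two cis methyl groups on the four-membered ring: the C7–CH3 and C8–CH3 bonds of the bicyclo[4.2.0]octane core (cyclobutane C1–C8–C7–C6 cis-fused to carbocycle C1–C6). In one flask a methylcuprate adds to C8 of a fused cyclobutene ester and the C7 enolate is methylated, forming both bonds and both stereocentres. The step exploits the fold of the core: the C1, C8 and C7 methyls all lie on the convex face, while the C7 acyl carbon (later the pyranone) is left under the six-membered ring. The precursor is enantiopure cyclobutene ester 14, made from a resolved Diels–Alder adduct by Ramberg–Bäcklund contraction; its endo C5 methyl shields the concave face.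

Key step: step 9

Assumption: which antipode of 1-phenylethylamine gives the less soluble salt of the wanted hemiester must be found by trial.

Locants C1–C8 are those of the bicyclo[4.2.0]octane core: C1 is the methylated ring-fusion carbon, C6 the ring-fusion CH, C7 is bonded to C6 and C8 to C1. "Convex" is the cyclobutane face carrying the C1 methyl and C6–H; "concave" is the face carrying C2 and C5. Compounds 3 and 4 are racemic, with the enantiomer that is carried on drawn.

Step 1
Reactants: 1 citraconic anhydride; 2 (E)-2-methylpenta-1,3-diene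
Product: 3 racemic cis-3a,5,7-trimethyl-3a,4,7,7a-tetrahydro-2-benzofuran-1,3-dione (endo adduct)
Conditions: toluene, BHT (cat.), 110 °C, sealed vessel
Reagents that add atoms: none
Why: Diels–Alder reaction in which the methylated dienophile carbon bonds to the unsubstituted CH2 terminus of the diene (least hindered, largest HOMO coefficient), the cyclic Z dienophile gives the cis ring fusion and the endo transition state puts the methyl of the (E)-propenyl end cis to the anhydride ring, so three stereocentres are set in relative terms.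

Step 2
Reactants: 3 racemic anhydride
Product: 5 1-phenylethylammonium salt of the wanted hemiester, via racemic hemiester 4 (not isolated)
Conditions: MeOH, reflux; evaporate; 1-phenylethylamine (1 equiv, whichever enantiomer gives the less soluble salt with the wanted hemiester), EtOAc, recrystallise to constant rotation
Reagents that add atoms: methanol, CO; 1-phenylethylamine, CC(N)c1ccccc1
Why: Anhydride methanolysis at the less hindered carbonyl (on the CH, not on the quaternary carbon) followed by classical resolution through diastereomeric salt crystallisation, which creates no stereocentre but selects the antipode with the absolute configuration of the target.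

Step 3
Reactants: 5 hemiester salt
Product: 7 [6-(hydroxymethyl)-1,3,5-trimethylcyclohex-3-en-1-yl]methanol, via free hemiester 6 (not isolated)
Conditions: 2 M HCl/EtOAc partition; then LiAlH4, THF, 0 °C → reflux; aq. NaOH work-up
Reagents that add atoms: none
Why: Hydride reduction of the ester and the carboxylic acid to the two primary alcohols, which leaves the isolated trisubstituted alkene and all stereocentres untouched.

Step 4
Reactants: 7 diol
Product: 8 bis(methanesulfonate) of 7
Conditions: MsCl, Et3N, CH2Cl2, −10 → 0 °C
Reagents that add atoms: methanesulfonyl chloride, CS(=O)(=O)Cl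
Why: Sulfonylation of both primary alcohols through the sulfene pathway, which is fast even for the neopentyl-type hydroxyl on the C1 side.

Step 5
Reactants: 8 dimesylate
Product: 9 cis-fused 3a,5,7-trimethyl-1,3,3a,4,7,7a-hexahydro-2-benzothiophene
Conditions: Na2S·9H2O, DMF, 90 °C
Reagents that add atoms: sodium sulfide, [Na+].[Na+].[S-2]
Why: Double SN2 thioether formation in which sulfide first displaces the less hindered mesylate and the resulting thiolate closes the five-membered ring by 5-exo-tet attack, whose intramolecularity offsets the neopentyl retardation.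

Step 6
Reactants: 9 thiolane
Product: 10 cis-fused 3a,5,7-trimethyl-1,3,3a,4,7,7a-hexahydro-2-benzothiophene 2,2-dioxide
Conditions: 30% H2O2, (NH4)6Mo7O24·4H2O (cat.), EtOH, 0 °C → rt
Reagents that add atoms: hydrogen peroxide, OO
Why: Peroxomolybdate oxidation of sulfide to sulfone, which is far faster at sulfur than epoxidation of an isolated trisubstituted alkene.

Step 7
Reactants: 10 sulfone
Product: 11 methyl 3a,5,7-trimethyl-2,2-dioxo-1,3,3a,4,7,7a-hexahydro-2-benzothiophene-1-carboxylate (ester on core C7, C7 epimers)
Conditions: LiN(iPr)2 (2.2 equiv), THF, −78 °C; ClCO2Me, −78 °C; aq. NH4Cl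
Reagents that add atoms: methyl chloroformate, COC(=O)Cl
Why: Kinetic α-sulfonyl deprotonation should occur at the CH2 next to the ring-fusion CH (C7) and not at the neopentyl CH2 next to quaternary C1 (C8), and C-acylation of that carbanion gives the sulfonyl ester, which the second equivalent of base deprotonates at once so that it is not acylated twice; the new C7 centre is of no consequence because step 8 removes it.

Step 8
Reactants: 11 sulfonyl ester
Product: 14 methyl 1,3,5-trimethylbicyclo[4.2.0]octa-3,7-diene-7-carboxylate, via chloro sulfone 12 (not isolated), via episulfone 13 (not isolated)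
Conditions: NaH, THF, 0 °C; NCS, 0 °C → rt; then KOtBu, −78 → 0 °C
Reagents that add atoms: none
Why: Ramberg–Bäcklund reaction in which chlorination of the doubly activated C7 is followed by α'-deprotonation at C8, 1,3-displacement of chloride to the episulfone and loss of SO2, contracting the thiolane dioxide to the C7=C8 cyclobutene as established for fused cyclobutenes and for α-alkoxycarbonyl cyclic sulfones.

Step 9
Reactants: 14 cyclobutene ester
Product: 16 methyl 1,3,5,7,8-pentamethylbicyclo[4.2.0]oct-3-ene-7-carboxylate, via lithium enolate 15 (not isolated)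
Conditions: Me2CuLi (from CuI and 2 MeLi), Et2O, −78 → −30 °C; then MeI, HMPA/THF, −30 → 0 °C
Reagents that add atoms: lithium dimethylcuprate, [Li+].C[Cu-]C; iodomethane, CI
Why: Lithium dimethylcuprate forms a π-complex with the strained enoate and transfers CH3 to C8, the only β-carbon, giving lithium ester enolate 15, which MeI C-methylates once HMPA loosens the aggregate; this is the established three-component conjugate addition–enolate alkylation of cycloalkene carboxylates, applied to a cyclobutene ester whose ring strain makes it a willing acceptor. No ring is closed. C8 is set by the ring fusion, because the methyl arrives on the face carrying the C1 methyl and C6–H while the other face is walled in by the boat-shaped carbocycle (C2, C3=C4, C5). C7 is set by the same fold reinforced by the endo C5 methyl, which lies directly under C7, so MeI should reach the planar enolate only from the convex side and the new C7 methyl ends cis to the C8 and C1 methyls with the ester left concave. The step needs convex-face attack twice, the second time against the usual preference for alkylation trans to the fresh C8 substituent, and only the cis-fused C1–C6 ring and the C5 methyl enforce it. Over-alkylation and 1,2-addition are not expected, since the quaternary product has no acidic α-hydrogen and cuprates spare esters.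

Step 10
Reactants: 16 pentamethyl ester
Product: 17 (1,3,5,7,8-pentamethylbicyclo[4.2.0]oct-3-en-7-yl)methanol
Conditions: LiAlH4, Et2O, 0 °C → rt; aq. NaOH work-up
Reagents that add atoms: none
Why: Hydride reduction of the hindered ester to the neopentyl-type primary alcohol without touching the quaternary C7 centre.

Step 11
Reactants: 17 alcohol
Product: 18 1,3,5,7,8-pentamethylbicyclo[4.2.0]oct-3-ene-7-carbaldehyde
Conditions: Dess–Martin periodinane, CH2Cl2, rt
Reagents that add atoms: none
Why: Dess–Martin oxidation of a primary alcohol to an aldehyde that has no α-hydrogen and so cannot epimerise or over-react.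

Step 12
Reactants: 18 aldehyde; 19 methyl 2-methyl-3-oxopentanoate
Product: 21 methyl 5-hydroxy-2,4-dimethyl-3-oxo-5-(1,3,5,7,8-pentamethylbicyclo[4.2.0]oct-3-en-7-yl)pentanoate, via dianion 20 (not isolated)
Conditions: 19, NaH then n-BuLi, THF, 0 °C; add 18, −78 → 0 °C; aq. NH4Cl
Reagents that add atoms: none
Why: Aldol addition of the β-ketoester dianion through its more basic γ-carbon to the non-enolisable aldehyde; the new carbinol and methyl-bearing centres form as a mixture, which is harmless because all three become sp2 or are lost by step 14.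

Step 13
Reactants: 21 aldol adduct
Product: 22 methyl 2,4-dimethyl-3,5-dioxo-5-(1,3,5,7,8-pentamethylbicyclo[4.2.0]oct-3-en-7-yl)pentanoate
Conditions: Dess–Martin periodinane, CH2Cl2, rt
Reagents that add atoms: none
Why: Dess–Martin oxidation of the secondary alcohol to the 3,5-diketo ester under conditions that avoid retro-aldol cleavage.

Step 14
Reactants: 22 diketo ester
Product: 23 4-hydroxy-3,5-dimethyl-6-(1,3,5,7,8-pentamethylbicyclo[4.2.0]oct-3-en-7-yl)-2H-pyran-2-one
Conditions: DBU, toluene, rt → 60 °C
Reagents that add atoms: none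
Why: Base-mediated enolisation of the δ-ketone and lactonisation onto the ester with loss of methanol, the standard closure of 3,5-diketo esters to 4-hydroxy-2-pyranones.

Step 15
Reactants: 23 hydroxypyranone
Product: 25 2-methoxy-3,5-dimethyl-6-(1,3,5,7,8-pentamethylbicyclo[4.2.0]oct-3-en-7-yl)-4H-pyran-4-one, via pyrylium triflate 24 (not isolated)
Conditions: MeOTf, CH2Cl2, rt; aq. NaHCO3
Reagents that add atoms: methyl trifluoromethanesulfonate, COS(=O)(=O)C(F)(F)F
Why: O-methylation of the neutral pyranone by a hard alkylating agent at its most basic oxygen, the lactone carbonyl, gives a 4-hydroxy-2-methoxypyrylium salt whose deprotonation on work-up delivers the 2-methoxy-4-pyranone rather than the 4-methoxy-2-pyranone.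

Step 16
Reactants: 25 pyranone monoene
Product: 26 trans-3,4-dibromide of 25 (6-(3,4-dibromo-1,3,5,7,8-pentamethylbicyclo[4.2.0]octan-7-yl) pyranone)
Conditions: Br2 (1.0 equiv), CH2Cl2, −78 °C
Reagents that add atoms: bromine, BrBr
Why: Electrophilic anti addition of bromine to the only isolated alkene, the fully substituted and electron-poor pyranone double bonds being inert at low temperature; the two new C–Br centres are removed in step 17.

Step 17
Reactants: 26 dibromide
Product: 28 2-methoxy-3,5-dimethyl-6-(1,3,5,7,8-pentamethylbicyclo[4.2.0]octa-2,4-dien-7-yl)-4H-pyran-4-one, via allylic bromide 27 (not isolated)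
Conditions: DBU (excess), DMF, rt → 50 °C
Reagents that add atoms: none
Why: Twofold dehydrobromination in which anti-periplanar E2 loss of the tertiary C3 bromide toward C2 gives allylic bromide 27, which can only lose HBr toward C5–H because C1 is quaternary and C3 bears no hydrogen, giving the C2=C3–C4=C5 diene and erasing the C5 stereocentre; the temperature is kept low because the bicyclo[4.2.0]octadiene can open electrocyclically on heating.

Step 18
Reactants: 28 diene
Product: 29 CNP0183511.1 (2,5-epidioxide of 28)
Conditions: O2, methylene blue (cat.), hν (>500 nm), CH2Cl2, 0 °C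
Reagents that add atoms: oxygen, O=O
Why: [4+2] cycloaddition of singlet oxygen to the s-cis diene, which sets C2 and C5 by attack on the face carrying the C1 methyl and C6–H, because the other face is covered by the cyclobutane and its concave pyranone.

Compound list
1 | citraconic anhydride | CC1=CC(=O)OC1=O | starting material
2 | (E)-2-methylpenta-1,3-diene | C=C(C)/C=C/C | starting material
3 | racemic cis-3a,5,7-trimethyl-3a,4,7,7a-tetrahydro-2-benzofuran-1,3-dione, 7-methyl cis to the anhydride ring | O=C1OC(=O)[C@@]2(C)CC(C)=C[C@@H](C)[C@@H]12 | intermediate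
4 | racemic 6-(methoxycarbonyl)-1,3,5-trimethylcyclohex-3-ene-1-carboxylic acid, CO2H, CO2Me and 5-methyl all cis | OC(=O)[C@@]1(C)CC(C)=C[C@@H](C)[C@H]1C(=O)OC | intermediate
5 | 1-phenylethylammonium salt of the wanted enantiomer of 4 (the structures do not show the hand of the amine) | [O-]C(=O)[C@@]1(C)CC(C)=C[C@@H](C)[C@H]1C(=O)OC.CC([NH3+])c1ccccc1 | intermediate
6 | enantiopure 6-(methoxycarbonyl)-1,3,5-trimethylcyclohex-3-ene-1-carboxylic acid | OC(=O)[C@@]1(C)CC(C)=C[C@@H](C)[C@H]1C(=O)OC | intermediate
7 | [6-(hydroxymethyl)-1,3,5-trimethylcyclohex-3-en-1-yl]methanol, both CH2OH groups and the 5-methyl cis | OC[C@@]1(C)CC(C)=C[C@@H](C)[C@H]1CO | intermediate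
8 | bis(methanesulfonate) of 7 | CS(=O)(=O)OC[C@@]1(C)CC(C)=C[C@@H](C)[C@H]1COS(C)(=O)=O | intermediate
9 | cis-fused 3a,5,7-trimethyl-1,3,3a,4,7,7a-hexahydro-2-benzothiophene, 7-methyl cis to the thiolane ring | C1SC[C@@]2(C)CC(C)=C[C@@H](C)[C@@H]12 | intermediate
10 | 2,2-dioxide of 9 | O=S1(=O)C[C@@]2(C)CC(C)=C[C@@H](C)[C@H]2C1 | intermediate
11 | methyl 3a,5,7-trimethyl-2,2-dioxo-1,3,3a,4,7,7a-hexahydro-2-benzothiophene-1-carboxylate, ester on core C7, C7 epimers | O=S1(=O)C[C@@]2(C)CC(C)=C[C@@H](C)[C@H]2C1C(=O)OC | intermediate
12 | 1-chloro derivative of 11 (chlorine and ester on core C7) | O=S1(=O)C[C@@]2(C)CC(C)=C[C@@H](C)[C@H]2C1(Cl)C(=O)OC | intermediate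
13 | methyl 7,8-epithio-1,3,5-trimethylbicyclo[4.2.0]oct-3-ene-7-carboxylate S,S-dioxide (episulfone) | O=S1(=O)C2[C@@]3(C)CC(C)=C[C@@H](C)[C@H]3C12C(=O)OC | intermediate
14 | methyl 1,3,5-trimethylbicyclo[4.2.0]octa-3,7-diene-7-carboxylate, cis-fused, C5 methyl on the side of the four-membered ring | COC(=O)C1=C[C@@]2(C)CC(C)=C[C@@H](C)[C@@H]12 | intermediate
15 | lithium enolate of methyl 1,3,5,8-tetramethylbicyclo[4.2.0]oct-3-ene-7-carboxylate, C8 methyl convex | COC(O[Li])=C1[C@H](C)[C@@]2(C)CC(C)=C[C@@H](C)[C@@H]12 | intermediate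
16 | methyl 1,3,5,7,8-pentamethylbicyclo[4.2.0]oct-3-ene-7-carboxylate, C1, C7 and C8 methyls cis on the convex face, ester concave | COC(=O)[C@@]1(C)[C@H](C)[C@@]2(C)CC(C)=C[C@@H](C)[C@@H]12 | intermediate
17 | (1,3,5,7,8-pentamethylbicyclo[4.2.0]oct-3-en-7-yl)methanol, CH2OH concave | OC[C@@]1(C)[C@H](C)[C@@]2(C)CC(C)=C[C@@H](C)[C@@H]12 | intermediate
18 | 1,3,5,7,8-pentamethylbicyclo[4.2.0]oct-3-ene-7-carbaldehyde, CHO concave | O=C[C@@]1(C)[C@H](C)[C@@]2(C)CC(C)=C[C@@H](C)[C@@H]12 | intermediate
19 | methyl 2-methyl-3-oxopentanoate | CCC(=O)C(C)C(=O)OC | starting material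
20 | sodium lithium 2,4-dianion (bis-enolate) of 19 | CC=C(O[Li])C(C)=C(OC)O[Na] | intermediate
21 | methyl 5-hydroxy-2,4-dimethyl-3-oxo-5-(1,3,5,7,8-pentamethylbicyclo[4.2.0]oct-3-en-7-yl)pentanoate, diastereomers in the side chain | COC(=O)C(C)C(=O)C(C)C(O)[C@@]1(C)[C@H](C)[C@@]2(C)CC(C)=C[C@@H](C)[C@@H]12 | intermediate
22 | methyl 2,4-dimethyl-3,5-dioxo-5-(1,3,5,7,8-pentamethylbicyclo[4.2.0]oct-3-en-7-yl)pentanoate | COC(=O)C(C)C(=O)C(C)C(=O)[C@@]1(C)[C@H](C)[C@@]2(C)CC(C)=C[C@@H](C)[C@@H]12 | intermediate
23 | 4-hydroxy-3,5-dimethyl-6-(1,3,5,7,8-pentamethylbicyclo[4.2.0]oct-3-en-7-yl)-2H-pyran-2-one | O=C1OC([C@@]2(C)[C@H](C)[C@@]3(C)CC(C)=C[C@@H](C)[C@@H]23)=C(C)C(O)=C1C | intermediate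
24 | 4-hydroxy-2-methoxy-3,5-dimethyl-6-(1,3,5,7,8-pentamethylbicyclo[4.2.0]oct-3-en-7-yl)pyrylium trifluoromethanesulfonate | COc1[o+]c([C@@]2(C)[C@H](C)[C@@]3(C)CC(C)=C[C@@H](C)[C@@H]23)c(C)c(O)c1C.[O-]S(=O)(=O)C(F)(F)F | intermediate
25 | 2-methoxy-3,5-dimethyl-6-(1,3,5,7,8-pentamethylbicyclo[4.2.0]oct-3-en-7-yl)-4H-pyran-4-one | COc1oc([C@@]2(C)[C@H](C)[C@@]3(C)CC(C)=C[C@@H](C)[C@@H]23)c(C)c(=O)c1C | intermediate
26 | 6-(trans-3,4-dibromo-1,3,5,7,8-pentamethylbicyclo[4.2.0]octan-7-yl)-2-methoxy-3,5-dimethyl-4H-pyran-4-one | COc1oc([C@@]2(C)[C@H](C)[C@@]3(C)CC(C)(Br)C(Br)[C@@H](C)[C@@H]23)c(C)c(=O)c1C | intermediate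
27 | 6-(4-bromo-1,3,5,7,8-pentamethylbicyclo[4.2.0]oct-2-en-7-yl)-2-methoxy-3,5-dimethyl-4H-pyran-4-one | COc1oc([C@@]2(C)[C@H](C)[C@@]3(C)C=C(C)C(Br)[C@@H](C)[C@@H]23)c(C)c(=O)c1C | intermediate
28 | 2-methoxy-3,5-dimethyl-6-(1,3,5,7,8-pentamethylbicyclo[4.2.0]octa-2,4-dien-7-yl)-4H-pyran-4-one | COc1oc([C@@]2(C)[C@H](C)[C@@]3(C)C=C(C)C=C(C)[C@@H]23)c(C)c(=O)c1C | intermediate
29 | CNP0183511.1, the 2,5-epidioxide of 28 with the O–O bridge on the face of the C1 methyl and C6–H | COc1oc([C@@]2(C)[C@H](C)[C@@]3(C)[C@@H]4OO[C@@](C)(C=C4C)[C@@H]23)c(C)c(=O)c1C | target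

Total step count: 18. Longest linear sequence: 18 steps, from 1 to 29; 19 enters at step 12 without steps of its own.

Steps most likely to fail

Step 9. Methyl iodide may approach enolate 15 anti to the fresh C8 methyl, that is from the concave face, or discriminate poorly between the faces, so that the C7 configuration comes out inverted or mixed. The fallback exchanges the roles of the two C7 substituents and sets out from 14. The same cuprate addition is run, but the enolate is trapped with benzyl chloromethyl ether, which by the same facial preference gives benzyloxymethyl ester F1 (CH2OBn concave, ester convex). LiAlH4 gives alcohol F2 and MsCl/Et3N gives mesylate F3. LiEt3BH in refluxing THF then replaces the mesylate by hydride and gives benzyl ether F4, whose new C7 methyl is convex. Li in liquid NH3 cleaves the benzyl ether without touching the isolated alkene, and the route is rejoined at 17.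

Step 17. Loss of HBr from the tertiary C3 bromide may run toward the C3 methyl and give exocyclic methylene isomers, and the second elimination may be sluggish at the temperatures the diene tolerates. The fallback sets out from 25 and avoids bromine. Allylic hydroxylation with SeO2 (cat.) and t-BuOOH in CH2Cl2 at the ring CH2 on the more substituted alkene terminus should give C2 allylic alcohol F5. MsCl/Et3N converts it into allylic mesylate F6, which is not stored. DBU at room temperature then removes methanesulfonic acid in a 1,4 sense; this can only involve C5–H, because C1 is quaternary and C3 has no hydrogen, and the route is rejoined at 28.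

Step 7. Deprotonation may compete at the C8 methylene and give the regioisomeric ester, which would place the carboxylate on the wrong cyclobutene carbon. The fallback does not depend on this regiochemistry and sets out from 10. LiN(iPr)2 and C2Cl6 give chloro sulfone F7 (either α-position serves), and KOtBu effects the Ramberg–Bäcklund contraction to cyclobutene F8 (1,3,5-trimethylbicyclo[4.2.0]octa-3,7-diene). 9-BBN hydroborates the strained disubstituted alkene in preference to the trisubstituted one and places boron on C7, away from quaternary C1, and NaBO3 oxidation gives cyclobutanol F9. Dess–Martin oxidation gives cyclobutanone F10, and KN(SiMe3)2 with PhNTf2 gives enol triflate F11 by deprotonation at the C8 methylene. Methoxycarbonylation with Pd(OAc)2, PPh3, CO, MeOH and Et3N rejoins the route at 14, bypassing step 8 as well.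

Further compounds
F1 | step 9 | methyl 7-(benzyloxymethyl)-1,3,5,8-tetramethylbicyclo[4.2.0]oct-3-ene-7-carboxylate, CH2OBn concave and ester convex | COC(=O)[C@]1(COCc3ccccc3)[C@H](C)[C@@]2(C)CC(C)=C[C@@H](C)[C@@H]12
F2 | step 9 | [7-(benzyloxymethyl)-1,3,5,8-tetramethylbicyclo[4.2.0]oct-3-en-7-yl]methanol | OC[C@]1(COCc3ccccc3)[C@H](C)[C@@]2(C)CC(C)=C[C@@H](C)[C@@H]12
F3 | step 9 | methanesulfonate of F2 | CS(=O)(=O)OC[C@]1(COCc3ccccc3)[C@H](C)[C@@]2(C)CC(C)=C[C@@H](C)[C@@H]12
F4 | step 9 | 7-(benzyloxymethyl)-1,3,5,7,8-pentamethylbicyclo[4.2.0]oct-3-ene, C7 methyl convex | C[C@]1(COCc3ccccc3)[C@H](C)[C@@]2(C)CC(C)=C[C@@H](C)[C@@H]12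
F5 | step 17 | 6-(2-hydroxy-1,3,5,7,8-pentamethylbicyclo[4.2.0]oct-3-en-7-yl)-2-methoxy-3,5-dimethyl-4H-pyran-4-one, C2 configuration immaterial | COc1oc([C@@]2(C)[C@H](C)[C@@]3(C)C(O)C(C)=C[C@@H](C)[C@@H]23)c(C)c(=O)c1C
F6 | step 17 | methanesulfonate of F5 | COc1oc([C@@]2(C)[C@H](C)[C@@]3(C)C(OS(C)(=O)=O)C(C)=C[C@@H](C)[C@@H]23)c(C)c(=O)c1C
F7 | step 7 | 1-chloro-3a,5,7-trimethyl-1,3,3a,4,7,7a-hexahydro-2-benzothiophene 2,2-dioxide | O=S1(=O)C[C@@]2(C)CC(C)=C[C@@H](C)[C@H]2C1Cl
F8 | step 7 | 1,3,5-trimethylbicyclo[4.2.0]octa-3,7-diene | C1=C[C@@]2(C)CC(C)=C[C@@H](C)[C@@H]12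
F9 | step 7 | 1,3,5-trimethylbicyclo[4.2.0]oct-3-en-7-ol, C7 configuration immaterial | OC1C[C@@]2(C)CC(C)=C[C@@H](C)[C@@H]12
F10 | step 7 | 1,3,5-trimethylbicyclo[4.2.0]oct-3-en-7-one | O=C1C[C@@]2(C)CC(C)=C[C@@H](C)[C@@H]12
F11 | step 7 | 1,3,5-trimethylbicyclo[4.2.0]octa-3,7-dien-7-yl trifluoromethanesulfonate | FC(F)(F)S(=O)(=O)OC1=C[C@@]2(C)CC(C)=C[C@@H](C)[C@@H]12
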